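**Remarks on the chemistry (assumptions)**
- The target has a mirror plane through the midpoints of the C1–C4 and C2–C3 bonds (meso). Only relative configuration has to be set; intermediates without this plane are racemic and one enantiomer is drawn.
- Commercial 1 is taken to be the usual cis,trans,cis isomer, with the two anhydride rings on opposite faces of the four-membered ring.
- Locants C1–C4 follow the target (C1, C4 quaternary; C2, C3 carboxyl-bearing). Primed locants (O1', C2' … C6') belong to the pyranone rings.

## Analysis of the target

The core is a cyclobutane (C1–C4). C1 and C4 each carry a methyl group and a 4-methoxy-3-methyl-2-pyranone ring bonded through C6', and C2 and C3 each carry a carboxylic acid. All four ring carbons are stereocentres, and two of them (C1, C4) are quaternary and adjacent. Read from the SMILES, the two pyranones are cis to each other on one face, the two carboxyl groups are cis to each other on the other face, and both methyl groups lie on the carboxyl face. Going round the ring, the carbon substituents pyranone/CO2H/CO2H/pyranone are therefore related cis (C1/C4), trans (C1/C2), cis (C2/C3), trans (C3/C4). The methoxypyranones are vinylogous carbonates that hydroxide and other hard nucleophiles open, and they are photoactive; C2 and C3 can epimerise whenever their carboxyl groups are esters under base. Three things make the synthesis hard: vicinal quaternary stereocentres on a four-membered ring in a fixed relation to C2/C3, two pairs of carbons that all start at the carboxyl oxidation level and must be told apart, and two heteroaryl rings to be built on neighbouring neopentyl positions whose cis arms can react with each other. The strategy rests on one feature: the cis,trans,cis array of four carbon substituents on C1–C4 is exactly that of 1, where C1/C4 and C2/C3 are the ring-fusion carbons of two anhydrides. The target core differs from 1 only by the two methyl groups that replace the ring-fusion hydrogens at C1 and C4.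

## Retrosynthetic reasoning

**19 ⇒ 18.** The last bonds cut are the two O–C(CH3)3 bonds of tert-butyl esters on the C2 and C3 carboxyl groups. The acids must stay masked through every basic step, and the mask must leave under conditions a 4-methoxy-2-pyranone survives. Acidolysis meets this; saponification would open the lactones.

**18 ⇒ 17.** The two O4'–CH3 bonds are cut next. The methyl ethers are put on late because the free 4-hydroxy-2-pyranone is what ring closure delivers, and its O-methylation is a standard ambident alkylation whose preference for the 4-oxygen is known.

**17 ⇒ 16 ⇒ 15 ⇒ 13 + 14.** Each pyranone is opened at the lactone bond O1'–C2' and then cut at C5'–C6'. C6' is the carbon that C1 or C4 already carries; the other four ring carbons and the 3-methyl group come from the commercial keto ester 14. The C5'–C6' bond is made at the aldehyde oxidation level (dialdehyde 13, γ-aldol, then oxidation to 16) and not by acylation. After a first acylation, the acidic C5' of one arm would sit next to a still electrophilic acyl group on the cis neighbour, and a Dieckmann-type five-membered ring closure would be hard to avoid. With two formyl groups the only event between the arms is reversible hemiacetal formation. Both arms are trans to both ester groups, so the esters cannot be reached intramolecularly.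

**13 ⇒ 12 ⇒ 11 ⇒ 9.** The two formyl carbons are traced back to the carbonyl carbons of a cis-fused N-benzyl imide. The imide is not hydrolysed to carboxylic acids, because that would erase the distinction between the C1/C4 pair and the C2/C3 pair. Instead it is reduced: a borohydride takes one imide carbonyl to the alcohol (10), the alcohol expels 2 from the remaining amide to give lactone 11, and a second hydride reduction and a double oxidation give 13. Borohydrides discriminate imide and lactone carbonyls from tert-butyl esters, so no extra protection is needed.

**9 ⇒ 8.** The two ester O–C bonds are cut to the diacid 8. Esterification is placed after the methylation on purpose, since the free acids are what makes the methylation site-selective.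

**8 ⇒ 5 + 6 (through 7).** This is the central disconnection: the C1–CH3 and C4–CH3 bonds. Removing the methyl groups turns both quaternary centres into the ring-fusion CH carbons of imide 5. Forward, each hydrogen α to the imide is removed and replaced by a methyl group from 6. The imide activates exactly the two positions that need a methyl group, and the ring fusion leaves only one possible configuration for each new centre.

**5 ⇒ 1 + 2 (through 3 and 4).** The two C–N bonds of the imide are cut, leading to the symmetric dianhydride 1 and amine 2. One of the two equivalent anhydrides is converted to the imide and the other is hydrolysed. The imide then distinguishes C1/C4 from C2/C3, acidifies C1–H and C4–H, and keeps C1/C4 cis.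

## Alternatives that were turned down

**Alternative 1:** The cyclobutane is cut at C1–C2 and C3–C4 into maleic anhydride A2 and a tetrasubstituted alkene that already carries both pyranones, the 3,4-bis(pyranonyl)-2,5-dihydrothiophene A1. Its CH2–S–CH2 bridge stands in for the two cis methyl groups. The forward key step is a sensitised [2+2] photocycloaddition giving the thiolane- and anhydride-fused cyclobutane A3; reductive desulfurisation (Raney Ni) and anhydride hydrolysis would then give 19.
- For: it is highly convergent, the finished heteroaryl rings are carried in, the four-membered ring and all four stereocentres form in one step, and the tether guarantees the C1/C4 cis relation.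
- Against: the relation between the two pairs is not enforced. A2 must add with its anhydride ring on the thiolane side and away from the pyranones, and sterics and π-overlap with the pyranones pull in opposite directions. A1 is a cis-1,2-diheteroaryl alkene, so 6π photocyclisation between the two rings and the photochemistry of the pyranones themselves compete. The desulfurisation must spare four pyranone C=C bonds. A1 needs a synthesis of its own.
- Comparison: Alternative 1 is clearly stronger on step count and convergence. The chosen route offers in its place that no configuration depends on a facial or orientational preference (each is bought or geometrically forced) and that no light is used on a pyranone.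

**Alternative 2:** The C2–C3 bond and both carboxyl groups are disconnected. C2 and C3 become the bridgeheads of a bicyclo[2.2.0]hexene A5, whose cyclobutene is later cleaved by ozonolysis to the two acids. A5 comes from cis-1,2-dimethylcyclohexa-3,5-diene-1,2-dicarboxylic anhydride A4 by disrotatory 4π photocyclisation of the diene.
- For: the methyl groups and the anhydride are in place before the ring forms, so no quaternary centre is made on a cyclobutane. Both cis relations are ring-enforced. The C1/C4 pair (anhydride) and the C2/C3 pair (alkene, then acids) come out differentiated without extra steps.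
- Against: the relation between the pairs depends on the direction of disrotation. The cyclobutene must end up anti to the anhydride ring, which means syn to both methyl groups, and two methyl groups against an anhydride ring is not a clear bias. A4 has to be made, with a diene next to two quaternary carbons. A5 is a strained bicycle that can revert thermally. After ozonolysis the whole pyranone campaign still remains.
- Comparison: on differentiating the two pairs Alternative 2 is as strong or stronger; the chosen route spends an imide and a reduction–lactonisation on that task. The chosen route offers instead a C1/C2 relation that is purchased, not decided in a photoreaction, and a bulk starting material.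

**Alternative 3:** Both pyranones are opened at O1'–C6', leading to the bis(alkynyl keto ester) A6, with arms C6'≡C5'–C4'(=O)–C3'H(CH3)–CO2t-Bu. Forward, Ph3PAuNTf2 (monovalent gold) activates each alkyne, the tert-butyl ester carbonyl oxygen attacks C6' in a 6-endo-dig closure, and the tert-butyl group is lost as the alkene. The product is the bis(4-hydroxy-3-methyl-2-pyranone) di-tert-butyl ester A7, which is the same compound as 17.
- For: the closure is neutral and mild, both rings close at once, no oxidation step is needed, and no enolisable 1,3,5-tricarbonyl arms sit side by side. On that point it is stronger than steps 7–9 of the chosen route.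
- Against: it answers only the pyranone problem. A6 still needs the cyclobutane with both quaternary centres and two carbon handles on C1/C4, which means something like 13 and the chemistry leading to it. From 13, A6 takes alkyne homologation at two neopentyl positions and a double acylation with a methylmalonyl unit whose acidic C–H quenches acetylides. The ynone arms are also strong Michael acceptors.
- Comparison: it is a complement, not a rival, and could be grafted on at 13. The chosen strategy supplies the stereodefined core, and its three classical steps from commercial 14 are no longer than the route through A6.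

Key step: step 2

## Route

**Step 1**
Reactants: 1 cis,trans,cis-cyclobutane-1,2,3,4-tetracarboxylic dianhydride; 2 benzylamine
Product: 5 3-benzyl-2,4-dioxo-3-azabicyclo[3.2.0]heptane-6,7-dicarboxylic acid (meso; the two CO2H groups cis to each other and trans to the imide ring), via amic acid anhydride 3 (not isolated), via imide anhydride 4 (not isolated)
Conditions: 1 (3 equiv), DMF, 0 °C; 2 (1 equiv, slow addition), rt; Ac2O, NaOAc, 80 °C; H2O, 60 °C; NaHCO3/EtOAc wash, then HCl, EtOAc extraction
Reagents that add atoms: benzylamine (2), NCc1ccccc1; water, O
Why: Amine acylation by one anhydride of excess 1 gives 3, chemical imidisation closes the cis-fused succinimide 4, and hydrolysis opens the remaining anhydride. Excess of the cheap symmetric 1 and slow addition of 2 hold back the bis-imide; the neutral bis-imide and the water-soluble tetraacid from unreacted 1 are removed by acid–base extraction. No stereocentre is touched, since every ring-fusion carbon stays in a cis-fused five-membered ring until the final hydrolysis.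

**Step 2**
Reactants: 5; 6 iodomethane
Product: 8 3-benzyl-1,5-dimethyl-2,4-dioxo-3-azabicyclo[3.2.0]heptane-6,7-dicarboxylic acid (meso; both methyl groups on the face of the CO2H groups), via monomethyl imide diacid 7 (not isolated)
Conditions: LiN(i-Pr)2 (3.2 equiv), THF/DMPU (5:1), −78 °C; MeI (1.1 equiv), −78 to −40 °C; LiN(i-Pr)2 (1.5 equiv), −78 °C; MeI (3 equiv), −78 to −20 °C; 1 M HCl
Reagents that add atoms: iodomethane (6), CI
Why: The first two equivalents of LiN(i-Pr)2 turn the acids of 5 into lithium carboxylates and the next removes one imide α-hydrogen (C1–H) to give a lithium enolate, which attacks MeI in an SN2 C-alkylation to give 7; the sequence is repeated at C4–H to give 8. The closest known reaction type is the α-alkylation of cis-fused cyclic imide and lactam enolates at the ring-fusion carbon, together with the alkylation of cyclobutane-1,2-dicarboxylate enolates. No ring is closed. Site selectivity rests on acidity: an imide α-C–H is many pK units more acidic than a C–H next to a carboxylate, whose removal would need a geminal enediolate, so C2 and C3 are neither alkylated nor epimerised. Each new quaternary centre (C1, C4) is controlled by the ring fusion: the enolate carbon keeps three ring bonds and a 3-azabicyclo[3.2.0]heptane-2,4-dione can only be cis-fused, so the methyl group must bond on the face the hydrogen left, although that is the face of the neighbouring carboxylate. C- over O-alkylation is secured by the lithium counter-ion and the soft electrophile, and esterification of the carboxylates is held back by quenching cold. Racemic 7 converges on meso 8 because the second methylation obeys the same constraint.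

**Step 3**
Reactants: 8
Product: 9 di-tert-butyl 3-benzyl-1,5-dimethyl-2,4-dioxo-3-azabicyclo[3.2.0]heptane-6,7-dicarboxylate (meso)
Conditions: Cl3CC(=NH)Ot-Bu (5 equiv), BF3·OEt2 (cat.), CH2Cl2/cyclohexane, rt
Reagents that add atoms: tert-butyl 2,2,2-trichloroacetimidate, CC(C)(C)OC(=N)C(Cl)(Cl)Cl
Why: Acid-catalysed tert-butylation with a trichloroacetimidate goes through a tert-butyl cation equivalent captured by the carboxyl oxygen, so crowding at C2/C3 does not matter and the imide is inert. tert-Butyl esters are chosen because they resist borohydride, the dianion and DBU and leave with acid at the end.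

**Step 4**
Reactants: 9
Product: 11 di-tert-butyl 1,5-dimethyl-2-oxo-3-oxabicyclo[3.2.0]heptane-6,7-dicarboxylate (racemic γ-lactone; ester groups cis to each other and trans to the lactone ring), via hydroxy amide 10 (not isolated)
Conditions: NaBH4 (6 equiv), i-PrOH/H2O (6:1), rt to 40 °C; then AcOH to pH 5, 80 °C
Reagents that add atoms: none
Why: Exhaustive borohydride reduction of a cyclic imide, as in the reductive cleavage of phthalimides and the ring-opening reduction of succinimides: hydride adds to one imide carbonyl, the hydroxylactam opens to the formyl amide, and a second hydride gives 10. In warm AcOH the cis hydroxymethyl group attacks the neighbouring amide and expels benzylamine to give the lactone. tert-Butyl esters do not react with NaBH4 and lie trans to the reacting groups, so they cannot take part.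

**Step 5**
Reactants: 11
Product: 12 di-tert-butyl 3,4-bis(hydroxymethyl)-3,4-dimethylcyclobutane-1,2-dicarboxylate (meso; hydroxymethyl groups cis to each other and trans to the ester groups)
Conditions: LiBH4 (3 equiv), MeOH (1 equiv), THF, 0 °C to rt
Reagents that add atoms: none
Why: LiBH4 reduces lactones to diols but attacks hindered tert-butyl esters only slowly (chemoselective hydride reduction). The trans relation of each new alcohol to both esters rules out relactonisation.

**Step 6**
Reactants: 12
Product: 13 di-tert-butyl 3,4-diformyl-3,4-dimethylcyclobutane-1,2-dicarboxylate (meso; formyl groups cis to each other)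
Conditions: (COCl)2, DMSO, CH2Cl2, −78 °C; Et3N, −78 to 0 °C
Reagents that add atoms: none
Why: Swern oxidation: both alcohols are converted to alkoxysulfonium ions before base is added, so no hydroxy aldehyde is left to close to a lactol and be over-oxidised. Neither formyl carbon has an α-hydrogen, so the dialdehyde can neither enolise nor epimerise.

**Step 7**
Reactants: 13; 14 ethyl 2-methyl-3-oxobutanoate
Product: 15 di-tert-butyl 3,4-bis(5-ethoxy-1-hydroxy-4-methyl-3,5-dioxopentyl)-3,4-dimethylcyclobutane-1,2-dicarboxylate (mixture of carbinol and C3' epimers; ring configuration unchanged)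
Conditions: 14 (5 equiv), NaH, THF, 0 °C; n-BuLi, 0 °C; then 13, −78 to 0 °C; cold 1 M HCl to pH 4
Reagents that add atoms: ethyl 2-methyl-3-oxobutanoate (14), CCOC(=O)C(C)C(C)=O
Why: γ-Aldol addition of an acetoacetate dianion: the terminal carbanion is the more reactive site and adds fast even to neopentyl aldehydes. After the first addition the alkoxide may close reversibly onto the neighbouring formyl group; warming to 0 °C with excess dianion should carry the second addition through the open form, as organometallic additions to lactols do. The new carbinol and C3' centres are lost in steps 8 and 9, so their configuration is irrelevant.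

**Step 8**
Reactants: 15
Product: 16 di-tert-butyl 3,4-bis(5-ethoxy-4-methyl-3,5-dioxopentanoyl)-3,4-dimethylcyclobutane-1,2-dicarboxylate (bis 3,5-diketo ester; largely enolised)
Conditions: Dess–Martin periodinane (3 equiv), NaHCO3, CH2Cl2, 0 °C to rt
Reagents that add atoms: none
Why: Dess–Martin oxidation of δ-hydroxy-β-keto esters to 3,5-diketo esters is the standard second step of this pyranone construction. It is neutral and fast on hindered secondary alcohols, and the product is stabilised as the enolised β-diketone.

**Step 9**
Reactants: 16
Product: 17 di-tert-butyl 3,4-bis(4-hydroxy-3-methyl-2-oxo-2H-pyran-6-yl)-3,4-dimethylcyclobutane-1,2-dicarboxylate (meso)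
Conditions: DBU (4 equiv), toluene, rt to 60 °C; then 1 M HCl
Reagents that add atoms: none
Why: Base-mediated lactonisation: the enolate oxygen at C6' attacks the ethyl ester C2' (6-exo-trig) and ethoxide is lost irreversibly, giving the aromatic-like 4-hydroxy-2-pyranone. Both arms are present as delocalised diketone enolates and are therefore poor electrophiles towards each other, which should hold back aldol reaction between the arms.

**Step 10**
Reactants: 17
Product: 18 di-tert-butyl 3,4-bis(4-methoxy-3-methyl-2-oxo-2H-pyran-6-yl)-3,4-dimethylcyclobutane-1,2-dicarboxylate (meso)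
Conditions: Me2SO4 (4 equiv), K2CO3, acetone, 50 °C
Reagents that add atoms: dimethyl sulfate, COS(=O)(=O)OC
Why: O-Alkylation of the ambident 4-hydroxy-2-pyranone anion; with Me2SO4 and K2CO3 in acetone the 4-oxygen is the preferred site, giving the 4-methoxy-2-pyranone and not the 2-methoxy-4-pyranone. The tert-butyl esters and the ring stereocentres are untouched by the weak base.

**Step 11**
Reactants: 18
Product: 19 CNP0574758.1, 3,4-bis(4-methoxy-3-methyl-2-oxo-2H-pyran-6-yl)-3,4-dimethylcyclobutane-1,2-dicarboxylic acid (meso; pyranones cis on one face and CO2H cis with both methyl groups on the other)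
Conditions: CF3CO2H/CH2Cl2 (1:3), 0 °C to rt
Reagents that add atoms: none
Why: Acidolysis of tert-butyl esters (E1 loss of the tert-butyl cation as 2-methylpropene) needs no nucleophile, so the lactone and vinylogous ester functions of the methoxypyranones are not attacked. C2 and C3 do not epimerise in acid at room temperature.

## Compound list

1 | cis,trans,cis-cyclobutane-1,2,3,4-tetracarboxylic dianhydride | O=C1OC(=O)[C@H]2[C@@H]3C(=O)OC(=O)[C@@H]3[C@H]21 | starting material
2 | benzylamine | NCc1ccccc1 | starting material
3 | 3-(benzylcarbamoyl)cyclobutane-1,2,4-tricarboxylic acid 1,2-anhydride (amide and acid cis to each other, trans to the anhydride; racemic) | O=C1OC(=O)[C@H]2[C@H](C(=O)NCc3ccccc3)[C@H](C(=O)O)[C@H]21 | intermediate (not isolated)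
4 | N-benzyl imide anhydride of the tetracarboxylic acid (imide and anhydride rings on opposite faces) | O=C1OC(=O)[C@H]2[C@@H]3C(=O)N(Cc4ccccc4)C(=O)[C@@H]3[C@H]21 | intermediate (not isolated)
5 | 3-benzyl-2,4-dioxo-3-azabicyclo[3.2.0]heptane-6,7-dicarboxylic acid (meso) | c1ccc(CN2C(=O)[C@H]3[C@H](C(=O)O)[C@H](C(=O)O)[C@H]3C2=O)cc1 | intermediate
6 | iodomethane | CI | starting material
7 | 3-benzyl-1-methyl-2,4-dioxo-3-azabicyclo[3.2.0]heptane-6,7-dicarboxylic acid (racemic) | c1ccc(CN2C(=O)[C@@]3(C)[C@H](C(=O)O)[C@H](C(=O)O)[C@H]3C2=O)cc1 | intermediate (not isolated)
8 | 3-benzyl-1,5-dimethyl-2,4-dioxo-3-azabicyclo[3.2.0]heptane-6,7-dicarboxylic acid (meso) | c1ccc(CN2C(=O)[C@@]3(C)[C@H](C(=O)O)[C@H](C(=O)O)[C@@]3(C)C2=O)cc1 | intermediate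
9 | di-tert-butyl ester of 8 (meso) | c1ccc(CN2C(=O)[C@@]3(C)[C@H](C(=O)OC(C)(C)C)[C@H](C(=O)OC(C)(C)C)[C@@]3(C)C2=O)cc1 | intermediate
10 | di-tert-butyl 3-(benzylcarbamoyl)-4-(hydroxymethyl)-3,4-dimethylcyclobutane-1,2-dicarboxylate (racemic) | O=C(NCc1ccccc1)[C@@]1(C)[C@H](C(=O)OC(C)(C)C)[C@H](C(=O)OC(C)(C)C)[C@@]1(C)CO | intermediate (not isolated)
11 | di-tert-butyl 1,5-dimethyl-2-oxo-3-oxabicyclo[3.2.0]heptane-6,7-dicarboxylate (racemic) | O=C1[C@@]2(C)[C@H](C(=O)OC(C)(C)C)[C@H](C(=O)OC(C)(C)C)[C@@]2(C)CO1 | intermediate
12 | di-tert-butyl 3,4-bis(hydroxymethyl)-3,4-dimethylcyclobutane-1,2-dicarboxylate (meso) | OC[C@@]1(C)[C@H](C(=O)OC(C)(C)C)[C@H](C(=O)OC(C)(C)C)[C@@]1(C)CO | intermediate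
13 | di-tert-butyl 3,4-diformyl-3,4-dimethylcyclobutane-1,2-dicarboxylate (meso) | O=C[C@@]1(C)[C@H](C(=O)OC(C)(C)C)[C@H](C(=O)OC(C)(C)C)[C@@]1(C)C=O | intermediate
14 | ethyl 2-methyl-3-oxobutanoate | CCOC(=O)C(C)C(C)=O | starting material
15 | bis(δ-hydroxy-β-keto ester) from double γ-aldol addition (epimer mixture in the arms) | CCOC(=O)C(C)C(=O)CC(O)[C@@]1(C)[C@H](C(=O)OC(C)(C)C)[C@H](C(=O)OC(C)(C)C)[C@@]1(C)C(O)CC(=O)C(C)C(=O)OCC | intermediate
16 | bis(3,5-diketo ester) | CCOC(=O)C(C)C(=O)CC(=O)[C@@]1(C)[C@H](C(=O)OC(C)(C)C)[C@H](C(=O)OC(C)(C)C)[C@@]1(C)C(=O)CC(=O)C(C)C(=O)OCC | intermediate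
17 | di-tert-butyl 3,4-bis(4-hydroxy-3-methyl-2-oxo-2H-pyran-6-yl)-3,4-dimethylcyclobutane-1,2-dicarboxylate | Cc1c(O)cc([C@@]2(C)[C@H](C(=O)OC(C)(C)C)[C@H](C(=O)OC(C)(C)C)[C@@]2(C)c2cc(O)c(C)c(=O)o2)oc1=O | intermediate
18 | di-tert-butyl 3,4-bis(4-methoxy-3-methyl-2-oxo-2H-pyran-6-yl)-3,4-dimethylcyclobutane-1,2-dicarboxylate | COc1cc([C@@]2(C)[C@H](C(=O)OC(C)(C)C)[C@H](C(=O)OC(C)(C)C)[C@@]2(C)c2cc(OC)c(C)c(=O)o2)oc(=O)c1C | intermediate
19 | CNP0574758.1 | COc1cc([C@@]2(C)[C@H](C(=O)O)[C@H](C(=O)O)[C@@]2(C)c2cc(OC)c(C)c(=O)o2)oc(=O)c1C | target

## Step count and risk

Total: 11 steps. Longest linear sequence: 11 steps (1 to 19); 2, 6 and 14 are purchased.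

**Step 2 (key step).** The second enolisation and alkylation take place next to the new quaternary centre and on the face of the neighbouring carboxylate, so they may stop at 7. The trilithiated species may aggregate or precipitate, and the carboxylates may be O-methylated if the mixture warms. Fallback, from 5 to 9: the acids are esterified first with tert-butyl trichloroacetimidate to the unmethylated imide di-tert-butyl ester F1. This neutral, soluble substrate is methylated twice with KN(SiMe3)2/MeI in THF at −78 °C, through the monomethyl imide di-tert-butyl ester F2, to reach 9 directly. Site selectivity then rests on the choice of base: a silylamide is strong enough for the imide α-C–H but barely for a hindered tert-butyl ester. The price is that C2/C3 lose the protection against epimerisation that the carboxylates give.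

**Step 4.** The reduction may stop at the ring-closed hydroxylactam, because the two quaternary carbons favour the closed form over the formyl amide that must be reduced. Expulsion of benzylamine from 10 may also be slow enough for the hot acid to start removing tert-butyl groups. Fallback, from 8 to 11, by hydrolysis instead of reduction:
- NaOH (aq), then 6 M HCl at reflux opens the imide and cleaves the amic acid with help from the neighbouring carboxyl group, giving 1,2-dimethylcyclobutane-1,2,3,4-tetracarboxylic acid F3.
- Ac2O closes the only two possible cis pairs to the dimethyl dianhydride F4.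
- KOt-Bu (1 equiv, THF, −40 °C) opens only the unhindered C2/C3 anhydride, giving the mono-tert-butyl half ester F5.
- tert-Butyl trichloroacetimidate gives the di-tert-butyl ester C1/C4 anhydride F6.
- NaBH4 reduces the remaining anhydride to the hydroxy acid, which lactonises on mild acidification to 11.

**Step 7.** The reaction may stall after the first addition: the alkoxide closes onto the neighbouring formyl group as a lactolate that reopens slowly, while the dianion decays on warming and the second neopentyl carbonyl is more crowded. Fallback, from 13 to 17, with a small, thermally robust nucleophile and a different ring construction: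
- MeMgBr (excess, THF, 0 °C to rt) can be driven through the lactolate and gives the bis(1-hydroxyethyl) compound F7.
- Dess–Martin periodinane gives the diacetyl compound F8.
- LiN(i-Pr)2 with Me3SiCl present (−78 °C) gives the bis(trimethylsilyl enol ether) F9.
- 2-Methylpropanedioyl dichloride (CC(C(=O)Cl)C(=O)Cl; Et2O, −78 °C to rt) annulates each silyl enol ether to a 4-hydroxy-3-methyl-2-pyranone, the known reaction of silyl enol ethers with malonyl dichlorides. This gives 17 and bypasses steps 8 and 9.

**Step 10.** The pyranone anion is ambident: methylation at the 2-oxygen of one or both rings gives 2-methoxy-4-pyranone isomers, and with two rings any leakage is multiplied. Fallback, from 13 to 18, bringing the methyl ether in with the building block: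
- 14 is converted with HC(OMe)3/H2SO4 (cat.) to ethyl (E)-3-methoxy-2-methylbut-2-enoate F10.
- Its lithium dienolate (LiN(i-Pr)2, THF, −78 °C) adds through the γ-carbon to both formyl groups of 13, and each alkoxide lactonises onto the cis ester (the kavalactone construction), giving the bis(5,6-dihydro-4-methoxy-3-methyl-2-pyranone) F11.
- DDQ (dioxane, 100 °C) dehydrogenates both rings to 18, so no ambident alkylation takes place.

## Further compounds

F1 | step 2 | di-tert-butyl 3-benzyl-2,4-dioxo-3-azabicyclo[3.2.0]heptane-6,7-dicarboxylate (meso) | c1ccc(CN2C(=O)[C@H]3[C@H](C(=O)OC(C)(C)C)[C@H](C(=O)OC(C)(C)C)[C@H]3C2=O)cc1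
F2 | step 2 | di-tert-butyl 3-benzyl-1-methyl-2,4-dioxo-3-azabicyclo[3.2.0]heptane-6,7-dicarboxylate (racemic) | c1ccc(CN2C(=O)[C@@]3(C)[C@H](C(=O)OC(C)(C)C)[C@H](C(=O)OC(C)(C)C)[C@H]3C2=O)cc1
F3 | step 4 | 1,2-dimethylcyclobutane-1,2,3,4-tetracarboxylic acid (cis,trans,cis; methyl groups on the face of the C3/C4 carboxyl groups) | OC(=O)[C@@]1(C)[C@H](C(=O)O)[C@H](C(=O)O)[C@@]1(C)C(=O)O
F4 | step 4 | 1,2-dimethylcyclobutane-1,2,3,4-tetracarboxylic 1,2:3,4-dianhydride (rings on opposite faces) | O=C1OC(=O)[C@@]2(C)[C@@H]3C(=O)OC(=O)[C@@H]3[C@]21C
F5 | step 4 | mono-tert-butyl half ester of the C2/C3 pair, C1/C4 anhydride intact (racemic) | O=C1OC(=O)[C@@]2(C)[C@H](C(=O)OC(C)(C)C)[C@H](C(=O)O)[C@]21C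
F6 | step 4 | di-tert-butyl ester of the C2/C3 pair, C1/C4 anhydride intact (meso) | O=C1OC(=O)[C@@]2(C)[C@H](C(=O)OC(C)(C)C)[C@H](C(=O)OC(C)(C)C)[C@]21C
F7 | step 7 | di-tert-butyl 3,4-bis(1-hydroxyethyl)-3,4-dimethylcyclobutane-1,2-dicarboxylate (carbinol epimers) | CC(O)[C@@]1(C)[C@H](C(=O)OC(C)(C)C)[C@H](C(=O)OC(C)(C)C)[C@@]1(C)C(C)O
F8 | step 7 | di-tert-butyl 3,4-diacetyl-3,4-dimethylcyclobutane-1,2-dicarboxylate | CC(=O)[C@@]1(C)[C@H](C(=O)OC(C)(C)C)[C@H](C(=O)OC(C)(C)C)[C@@]1(C)C(C)=O
F9 | step 7 | di-tert-butyl 3,4-dimethyl-3,4-bis[1-(trimethylsilyloxy)vinyl]cyclobutane-1,2-dicarboxylate | C=C(O[Si](C)(C)C)[C@@]1(C)[C@H](C(=O)OC(C)(C)C)[C@H](C(=O)OC(C)(C)C)[C@@]1(C)C(=C)O[Si](C)(C)C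
F10 | step 10 | ethyl (E)-3-methoxy-2-methylbut-2-enoate | CCOC(=O)/C(C)=C(\C)OC
F11 | step 10 | di-tert-butyl 3,4-bis(4-methoxy-3-methyl-2-oxo-5,6-dihydro-2H-pyran-6-yl)-3,4-dimethylcyclobutane-1,2-dicarboxylate (C6' epimers) | COC1=C(C)C(=O)OC(C1)[C@@]2(C)[C@H](C(=O)OC(C)(C)C)[C@H](C(=O)OC(C)(C)C)[C@@]2(C)C1CC(OC)=C(C)C(=O)O1
A1 | alternative 1 | 3,4-bis(4-methoxy-3-methyl-2-oxo-2H-pyran-6-yl)-2,5-dihydrothiophene | COc1cc(C2=C(c3cc(OC)c(C)c(=O)o3)CSC2)oc(=O)c1C
A2 | alternative 1 | maleic anhydride | O=C1OC(=O)C=C1
A3 | alternative 1 | thiolane- and anhydride-fused bis(pyranonyl)cyclobutane | COc1cc([C@@]23CSC[C@@]3(c5cc(OC)c(C)c(=O)o5)[C@H]4C(=O)OC(=O)[C@@H]24)oc(=O)c1C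
A4 | alternative 2 | cis-1,2-dimethylcyclohexa-3,5-diene-1,2-dicarboxylic anhydride | C[C@@]12C=CC=C[C@]1(C)C(=O)OC2=O
A5 | alternative 2 | 2,3-dimethylbicyclo[2.2.0]hex-5-ene-2,3-dicarboxylic anhydride (cyclobutene anti to the anhydride) | C[C@@]12C(=O)OC(=O)[C@]1(C)[C@H]1C=C[C@@H]21
A6 | alternative 3 | di-tert-butyl 3,4-bis(5-tert-butoxy-4-methyl-3,5-dioxopent-1-ynyl)-3,4-dimethylcyclobutane-1,2-dicarboxylate | CC(C(=O)OC(C)(C)C)C(=O)C#C[C@@]1(C)[C@H](C(=O)OC(C)(C)C)[C@H](C(=O)OC(C)(C)C)[C@@]1(C)C#CC(=O)C(C)C(=O)OC(C)(C)C
A7 | alternative 3 | di-tert-butyl ester of the bis(4-hydroxy-3-methyl-2-pyranone), identical with 17 | Cc1c(O)cc([C@@]2(C)[C@H](C(=O)OC(C)(C)C)[C@H](C(=O)OC(C)(C)C)[C@@]2(C)c3cc(O)c(C)c(=O)o3)oc1=O
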